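## Structural features

Marchantin C is a macrocyclic bis(bibenzyl): four benzene rings in one 18-membered ring, joined in turn by two CH2CH2 bridges (ring A to ring B, ring C to ring D) and two diaryl ether oxygens (ring D C6–O–ring A, ring B C2–O–ring C). Ring A is 1,4-linked and ring C 1,3-linked. Ring B is 1,2,3-substituted (CH2 on C1, aryloxy on C2, OH on C3) and ring D is 1,2,4-substituted (OH on C1, CH2 on C4, aryloxy on C6). The molecule has no stereocentre and no configurationally fixed axis, so no stereochemical relationship has to be set. The sensitive groups are the two phenols, each ortho to an aryloxy group and therefore oxidisable, and they must be told apart; the diaryl ethers and benzylic CH2 groups are robust. The real difficulty is closing the 18-membered ring, which contains a para-bridged benzene, and doing so with full regiocontrol on rings B and D. The key step uses the fact that C4 of ring D, which carries the bridge carbon, is para to the hydroxyl on C1: an arylacetyl group placed on O1 can be moved to C4. An atom count confirms that the ester on O1 and the ketone on C4 both sit in 18-membered rings, as would a ketone on C2; C3 (19-membered, para to the ether oxygen) and C5 (17-membered) also have to be counted as competitors.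

## Logic of the disconnections

19 from 17: the O–CH3 bond on ring B is the only bond added. The ring B hydroxyl has to be inert and must not compete with the ring D hydroxyl as acyl acceptor, and a methyl ether passes base, hydrogenation, carbodiimide and superacid. The two phenols are thereby different from the first step on. The forward cleavage must spare both diaryl ethers.

17 from 15: the benzylic CH2 on ring D C4 is traced back to C=O, which is what an acyl shift leaves at that carbon. This turns an unfunctionalised bridge into a retron for aromatic acylation. The forward step must deoxygenate a para-hydroxyaryl ketone completely without transannular alkylation.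

15 from 13: the bond between ring D C4 and the carbonyl carbon is cut and the carbonyl carbon is put back on the oxygen of C1. The C–C macrocyclisation becomes an isomerisation of a ring that is already closed, ring D loses its carbon substituent and becomes a plain catechol unit, and its hydroxyl needs no separate protecting group. The forward step must deliver the acyl group to C4 and not to C2, C3 or C5, and must not hand it to another molecule.

13 from 11: the ester C(=O)–O bond is cut. Phenol acylation is a dependable ring closure and the open chain has two flexible sp3 bridges. The forward step needs high dilution and an activation that leaves the phenol alone.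

11 from 10: two hydrogens are removed from the A–B bridge and the ring D hydroxyl is masked as a benzyl ether. One hydrogenation undoes both, and the alkene geometry is irrelevant.

10 from 5 and 8: the C=C bond of the A–B bridge is cut (olefination). This splits the chain into two halves of two rings each. The ylide must tolerate a carboxylate.

8 from 6 and 7: the ring B C2–O bond is cut. The formyl group on ring B C1, needed for the olefination anyway, activates the neighbouring carbon for addition–elimination, which avoids a copper coupling on a hindered 2,6-disubstituted phenol. The acid is carried free, so no ester has to be made and removed. The forward step must displace at a carbon flanked by two substituents.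

5 from 4, 4 from 3, 3 from 1 and 2: the C–P bond is cut, the benzylic alcohol is traced to the aldehyde, and the ring A C–O bond is cut para to that formyl group. All three forward steps are routine; the benzyl ether on the second catechol oxygen must survive them.

## Other disconnections considered

Alternative 1: The cut removes both aryl–C(sp) bonds of the A–B bridge, whose two carbons come from ethynyltrimethylsilane. In the forward sense the open dihalide A1 (ring A iodide, ring B C1 bromide, C–D bridge in place, both phenols as methyl ethers) would react with the silylacetylene under PdCl2(PPh3)2/CuI catalysis at the iodide first. Desilylation in the same pot would then let the free alkyne couple with the bromide and close the ring to the diarylalkyne A2. Saturation of the triple bond and cleavage of both methyl ethers would lead to 19.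
- In its favour: the iodide/bromide reactivity order sets the sequence of events without protecting groups, and the regiochemistry is fixed by the halogens. On regiocontrol and on precedent for the ring-closing reaction type it is better than the chosen plan. Both phenols are freed in one final operation, which is equal to the chosen endgame.
- Against it: A2 holds a rigid rod (para-phenylene plus alkyne) inside an 18-membered ring, so closure must bend the alkyne. The bromide on ring B is electron-rich and flanked by the aryloxy group, so oxidative addition should be slow while the terminal alkyne is exposed to oxidative dimerisation. The C–D bridge of A1 cannot be made by hydrogenation over palladium with both carbon–halogen bonds present.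
- Comparison: the chosen plan closes a flexible seco acid and only then makes the C–C bond, by a cationic substitution instead of a catalytic coupling. The step count is expected to be similar or somewhat higher for this alternative.

Alternative 2: The cut is the ring B C1–CH2 bond, with ring B at the cyclohexenone level derived from cyclohexane-1,3-dione. In A3 the ring A styrene would be hydroborated with 9-BBN and the alkylborane coupled with the enol triflate under PdCl2(dppf) catalysis and base, closing the ring to A4. Dehydrogenation of the cyclohexenone (for example with Pd/C at high temperature or Pd(O2CCF3)2 under O2) would aromatise ring B and reveal its hydroxyl, and cleavage of the ring D methyl ether would finish.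
- In its favour: the ring B hydroxyl comes out of the ketone, so ring B needs no protecting group and its 1,2,3 pattern is unambiguous; on this point it is better than the chosen plan. The sp3–sp2 coupling is flexible and its macrocyclic use is a known reaction type, again better on precedent.
- Against it: 9-BBN can also reduce enone carbonyls, so chemoselectivity between styrene and vinylogous ester is uncertain. The 2-aryloxy dione has to be made (for instance by O–H insertion with Rh2(OAc)4) and its mono-triflate is labile. Aromatisation inside the macrocycle is an extra forcing redox step that may also dehydrogenate the bibenzyl bridges.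
- Comparison: ring B is built instead of bought, the mechanism is organometallic instead of cationic, and the route is expected to be two or three steps longer.

Alternative 3: The cut is the diaryl ether bond between the ring A oxygen and ring D C6. In A5 the ring A phenoxide (Cs2CO3, DMF, high dilution) would displace the fluoride ortho to the formyl group and close the ring to the aldehyde A6. A Dakin or Baeyer–Villiger oxidation with hydrolysis of the formate would then give 17, where it joins the chosen route.
- In its favour: the position of the new bond is fixed by the fluorine, so there is no isomer problem, and macrocyclic SNAr etherification is a well-understood polar reaction. On certainty of the ring-closing event it is better than the chosen plan. The formyl group serves twice, as activator and as latent hydroxyl, which equals the double use of the ester in the chosen plan.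
- Against it: one formyl group is a weak activator, so the closure needs heat at high dilution with an aldehyde exposed to base. A5 needs both CH2CH2 bridges built beforehand with the aldehyde masked through olefination and hydrogenation, which adds protecting-group steps.
- Comparison: the chosen plan is shorter, because ring D needs no carbon handle and the C–D bridge carbons arrive with the arylacetic acid, but it rests on an untested step where this alternative rests on known ones.

Key step: step 8

Assumption (remark on the chemistry): 3-hydroxyphenylacetic acid and 2-fluoro-3-methoxybenzaldehyde are taken as commercial, and alkene 10 is used as its E/Z mixture because the double bond is saturated in the next step.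

## Route

Step 1
Reactants: 1 2-(benzyloxy)phenol; 2 4-fluorobenzaldehyde
Product: 3 4-[2-(benzyloxy)phenoxy]benzaldehyde
Conditions: K2CO3, DMF, 120 °C
Reagents that add atoms: none
Why: Nucleophilic aromatic substitution (SNAr): the para-formyl group stabilises the Meisenheimer adduct and fluoride is the best leaving group for this mechanism; the benzyl ether keeps the second catechol oxygen inert.

Step 2
Reactants: 3 4-[2-(benzyloxy)phenoxy]benzaldehyde
Product: 4 {4-[2-(benzyloxy)phenoxy]phenyl}methanol
Conditions: NaBH4, MeOH–THF, 0 °C
Reagents that add atoms: none
Why: Hydride reduction of an aromatic aldehyde with NaBH4 is chemoselective and leaves the benzyl and diaryl ethers untouched.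

Step 3
Reactants: 4 {4-[2-(benzyloxy)phenoxy]phenyl}methanol
Product: 5 {4-[2-(benzyloxy)phenoxy]benzyl}triphenylphosphonium bromide
Conditions: PPh3·HBr, MeCN, reflux
Reagents that add atoms: triphenylphosphine hydrobromide, [Br-].c1ccc(cc1)[PH+](c1ccccc1)c1ccccc1
Why: Direct phosphonium salt formation from a benzylic alcohol: protonation gives an electron-rich 4-aryloxybenzyl electrophile that PPh3 captures by substitution at the benzylic carbon, which saves a separate bromination.

Step 4
Reactants: 6 3-hydroxyphenylacetic acid; 7 2-fluoro-3-methoxybenzaldehyde
Product: 8 2-[3-(2-formyl-6-methoxyphenoxy)phenyl]acetic acid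
Conditions: K2CO3 (2.5 equiv), DMSO, 110 °C; then aq HCl
Reagents that add atoms: none
Why: SNAr at the fluorinated carbon ortho to the formyl group; the base turns 6 into its phenoxide–carboxylate, of which only the phenoxide is a competent nucleophile, and the carboxylate makes the benzylic CH2 too weakly acidic for condensation with the aldehyde. The product is purified by acid–base extraction.

Step 5
Reactants: 5 {4-[2-(benzyloxy)phenoxy]benzyl}triphenylphosphonium bromide; 8 2-[3-(2-formyl-6-methoxyphenoxy)phenyl]acetic acid
Product: 10 2-{3-[2-(2-{4-[2-(benzyloxy)phenoxy]phenyl}ethenyl)-6-methoxyphenoxy]phenyl}acetic acid (E/Z mixture), via phosphonium ylide 9 (not isolated)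
Conditions: KOtBu (2.3 equiv), THF, 0 °C to rt; then aq HCl
Reagents that add atoms: none
Why: Wittig olefination of an aromatic aldehyde with a semi-stabilised benzylic ylide; the extra equivalent of base holds the acid as its carboxylate, which the ylide does not attack. Both alkene isomers are acceptable, and the acidic product is separated from Ph3PO by extraction into base.

Step 6
Reactants: 10 2-{3-[2-(2-{4-[2-(benzyloxy)phenoxy]phenyl}ethenyl)-6-methoxyphenoxy]phenyl}acetic acid (E/Z mixture)
Product: 11 2-[3-(2-{2-[4-(2-hydroxyphenoxy)phenyl]ethyl}-6-methoxyphenoxy)phenyl]acetic acid
Conditions: H2 (1 atm), Pd/C, EtOAc–THF, rt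
Reagents that add atoms: none
Why: Heterogeneous catalytic hydrogenation saturates the stilbene double bond of both isomers and hydrogenolyses the benzyl ether in the same operation; the aryl ethers, the methyl ether and the acid are inert.

Step 7
Reactants: 11 2-[3-(2-{2-[4-(2-hydroxyphenoxy)phenyl]ethyl}-6-methoxyphenoxy)phenyl]acetic acid
Product: 13 18-membered macrolactone (ring D O1 aryl ester of the ring C arylacetic acid; ring B methyl ether; ring D C4 unsubstituted), via O-acylisourea 12 (not isolated)
Conditions: EDC·HCl, DMAP, DMAP·HCl, CHCl3, reflux; 11 added by syringe pump (final 1 mM)
Reagents that add atoms: none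
Why: Keck macrolactonisation (Steglich-type carbodiimide esterification at high dilution with DMAP·HCl as proton shuttle): the acid is activated as 12 and then as the N-acylpyridinium ion, which the ring D phenol attacks, while the carbodiimide does not react with the phenol. Any arylketene formed by elimination would be trapped by the same phenol to the same lactone.

Step 8
Reactants: 13 18-membered macrolactone
Product: 15 macrocyclic deoxybenzoin (18-membered ring; C=O on ring D C4; ring D hydroxyl free; ring B methyl ether), via seco acyl triflate 14 (not isolated)
Conditions: CF3SO3H (20 equiv), CH2Cl2, 0 °C to rt; 13 added slowly (final 2 mM)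
Reagents that add atoms: none
Why: Proposed new method: protonation of the ester carbonyl of 13 should break the acyl–O1 bond and release an arylacetylium ion, in equilibrium with the acyl triflate 14, that stays tied to the freed ring D phenol through rings C, B and A; attack of ring D C4 on this electrophile and loss of the C4 proton, a Friedel–Crafts acylation within the molecule, would give 15. The closest known reaction type is the acid-promoted Fries rearrangement of open-chain aryl arylacetates to 4-hydroxydeoxybenzoins, and the new element is that the migrating acyl group is part of the ring. One ring is closed, the 18-membered ring of the target, by electrophilic aromatic substitution in which C4 attacks the acylium carbon through an 18-membered transition ring, while the 18-membered lactone opens in the same event. No stereocentre is formed. The step needs regioselectivity for C4 over C2, C3 and C5 and chemoselectivity for ring D over rings A and B: C4 is para to the free hydroxyl, the strongest donor present, C3 and C5 are activated only by the weaker diaryl ether oxygen, attack at C2 would force the C1 hydroxyl into the interior of the macrocycle, and rings A and B can be reached only through strained 9- to 13-membered rings. A Brønsted superacid at low temperature is chosen because it forms no chelated metal phenoxide that would steer the acyl group ortho, and slow addition at high dilution should suppress acyl transfer between molecules. Return of the acyl group to oxygen only regenerates 13, whereas C-acylation is not reversed under these conditions, so the lactone should drain into the ketone.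

Step 9
Reactants: 15 macrocyclic deoxybenzoin
Product: 17 marchantin C ring B methyl ether, via benzylic carbinol 16 (not isolated)
Conditions: Et3SiH (5 equiv), CF3CO2H, CH2Cl2, 0 °C to rt
Reagents that add atoms: none
Why: Ionic hydrogenation: protonation of the para-hydroxyaryl ketone and hydride transfer from Et3SiH give 16, which ionises to a benzylic cation stabilised by the para-hydroxyl and is reduced again to CH2. The carbinol carbon of 16 forms racemic and its stereocentre disappears within the same step; phenol, methyl ether and diaryl ethers are inert.

Step 10
Reactants: 17 marchantin C ring B methyl ether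
Product: 19 marchantin C, via bis(dibromoboryl) ether 18 (not isolated)
Conditions: BBr3 (4 equiv), CH2Cl2, −78 to 0 °C; then H2O
Reagents that add atoms: none
Why: Lewis-acid cleavage of an aryl methyl ether: BBr3 binds the methoxy oxygen and bromide removes the methyl group by SN2, a path closed to the diaryl ethers; hydrolysis of 18 on work-up frees both phenols.

## Compound list

1 | 2-(benzyloxy)phenol | Oc1ccccc1OCc1ccccc1 | starting material
2 | 4-fluorobenzaldehyde | O=Cc1ccc(F)cc1 | starting material
3 | 4-[2-(benzyloxy)phenoxy]benzaldehyde | O=Cc1ccc(Oc2ccccc2OCc2ccccc2)cc1 | intermediate
4 | {4-[2-(benzyloxy)phenoxy]phenyl}methanol | OCc1ccc(Oc2ccccc2OCc2ccccc2)cc1 | intermediate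
5 | {4-[2-(benzyloxy)phenoxy]benzyl}triphenylphosphonium bromide | [Br-].c1ccc(cc1)[P+](Cc1ccc(Oc2ccccc2OCc2ccccc2)cc1)(c1ccccc1)c1ccccc1 | intermediate
6 | 3-hydroxyphenylacetic acid | OC(=O)Cc1cccc(O)c1 | starting material
7 | 2-fluoro-3-methoxybenzaldehyde | COc1cccc(C=O)c1F | starting material
8 | 2-[3-(2-formyl-6-methoxyphenoxy)phenyl]acetic acid | COc1cccc(C=O)c1Oc1cccc(CC(=O)O)c1 | intermediate
9 | {4-[2-(benzyloxy)phenoxy]benzylidene}triphenylphosphorane (ylide, formed in the flask) | c1ccc(cc1)P(=Cc1ccc(Oc2ccccc2OCc2ccccc2)cc1)(c1ccccc1)c1ccccc1 | intermediate
10 | 2-{3-[2-(2-{4-[2-(benzyloxy)phenoxy]phenyl}ethenyl)-6-methoxyphenoxy]phenyl}acetic acid (E/Z mixture) | COc1cccc(C=Cc2ccc(Oc3ccccc3OCc3ccccc3)cc2)c1Oc1cccc(CC(=O)O)c1 | intermediate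
11 | 2-[3-(2-{2-[4-(2-hydroxyphenoxy)phenyl]ethyl}-6-methoxyphenoxy)phenyl]acetic acid (seco hydroxy acid) | COc1cccc(CCc2ccc(Oc3ccccc3O)cc2)c1Oc1cccc(CC(=O)O)c1 | intermediate
12 | O-acylisourea from 11 and EDC (formed in the flask) | CCN=C(NCCCN(C)C)OC(=O)Cc1cccc(Oc2c(OC)cccc2CCc2ccc(Oc3ccccc3O)cc2)c1 | intermediate
13 | 18-membered macrolactone (ring D O1 ester of the ring C arylacetic acid; ring B methyl ether) | O=C1Cc2cccc(c2)Oc2c(OC)cccc2CCc2ccc(cc2)Oc2ccccc2O1 | intermediate
14 | seco acyl triflate (mixed anhydride of 11 and CF3SO3H, ring D phenol free; formed in the flask) | O=C(OS(=O)(=O)C(F)(F)F)Cc1cccc(Oc2c(OC)cccc2CCc2ccc(Oc3ccccc3O)cc2)c1 | intermediate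
15 | macrocyclic deoxybenzoin (C=O on ring D C4, ring D OH free, ring B OMe) | Oc1ccc2cc1Oc1ccc(cc1)CCc1cccc(OC)c1Oc1cccc(c1)CC2=O | intermediate
16 | benzylic carbinol from 15 (racemic, formed in the flask) | Oc1ccc2cc1Oc1ccc(cc1)CCc1cccc(OC)c1Oc1cccc(c1)CC2O | intermediate
17 | marchantin C ring B methyl ether | Oc1ccc2cc1Oc1ccc(cc1)CCc1cccc(OC)c1Oc1cccc(c1)CC2 | intermediate
18 | bis(dibromoboryl) ether of marchantin C (formed in the flask) | BrB(Br)Oc1ccc2cc1Oc1ccc(cc1)CCc1cccc(OB(Br)Br)c1Oc1cccc(c1)CC2 | intermediate
19 | marchantin C | Oc1ccc2cc1Oc1ccc(cc1)CCc1cccc(O)c1Oc1cccc(c1)CC2 | target

## Step count and least certain steps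

Total: 10 steps. Longest linear sequence: 9 steps (steps 1, 2, 3, 5, 6, 7, 8, 9, 10).

Step 8 (key step). The most likely failures are:
- acyl transfer between molecules outrunning delivery across the ring, which would give oligomeric esters and ketones;
- acylation at C2 or C3 instead of C4;
- plain return to the lactone because the freed phenol is deactivated in the superacid.

The fallback uses a known reaction type, the high-dilution Friedel–Crafts ring closure of ω-arylalkanoyl chlorides to macrocyclic aryl ketones. It sets out from 11. Methylation of the phenol with dimethyl sulfate and aqueous NaOH, with brief warming to hydrolyse any methyl ester, would give 2-[3-(2-methoxy-6-{2-[4-(2-methoxyphenoxy)phenyl]ethyl}phenoxy)phenyl]acetic acid F1. Oxalyl chloride with catalytic DMF would give its acid chloride F2. Slow addition of F2 to SnCl4 in CH2Cl2 at 0 °C at high dilution should acylate ring D para to its methoxy group and give the macrocyclic ketone dimethyl ether F3. Et3SiH in CF3CO2H would reduce it to marchantin C dimethyl ether F4, and BBr3 would cleave both methyl ethers, so the fallback comes back to the route at 19.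

Step 7. Oligomerisation (diolide and linear esters) may compete with ring closure, because the phenol is a weak nucleophile and the ring contains a para-bridged benzene. Ketene formation from the activated arylacetic acid followed by dimerisation is a second risk. The fallback moves the ring closure from the ester to the alkene and sets out from 3, with 8 as second component:
- cleavage of the benzyl ether of 3 with BCl3 and pentamethylbenzene (CH2Cl2, −78 °C) would give 4-(2-hydroxyphenoxy)benzaldehyde F5;
- methylenation with excess Ph3P=CH2 in THF would give 2-(4-ethenylphenoxy)phenol F6;
- the same methylenation of 8 would give 2-[3-(2-ethenyl-6-methoxyphenoxy)phenyl]acetic acid F7;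
- a bimolecular Steglich esterification (EDC·HCl, DMAP, CH2Cl2) would join them to the diene ester F8;
- ring-closing metathesis with the second-generation Grubbs catalyst RuCl2(=CHPh)(PCy3)(H2IMes) in dilute CH2Cl2 would close the ring to the macrocyclic stilbene lactone F9, in either alkene geometry;
- hydrogenation over Pd/C comes back to the route at 13.

Step 4. Displacement may be slow because the fluorinated carbon is flanked by two substituents and the methoxy donor destabilises the anionic adduct. The dipotassium salt of 6 may dissolve poorly, and prolonged heating with base may cause disproportionation of the aldehyde. The fallback replaces addition–elimination by copper catalysis and sets out from 6. Fischer esterification (MeOH, catalytic H2SO4) would give methyl 3-hydroxyphenylacetate F10. Ullmann ether coupling with 2-bromo-3-methoxybenzaldehyde (CuI, N,N-dimethylglycine, Cs2CO3, dioxane, 90 °C) would give methyl 2-[3-(2-formyl-6-methoxyphenoxy)phenyl]acetate F11. Saponification with LiOH in THF–H2O comes back to the route at 8.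

Step 9. The benzylic cation formed on ionisation of the carbinol may alkylate a neighbouring ring across the macrocycle. Alternatively the reduction may stall at the carbinol stage, because the para-hydroxyl stabilises the protonated ketone. The fallback avoids the free cation and sets out from 15: reduction with NaBH4 in MeOH would give 16 as an isolated compound, and hydrogenolysis of its benzylic C–O bond with H2 over Pd/C in AcOH containing a trace of HClO4 comes back to the route at 17. It makes no compound outside the list.

## Further compounds

F1 | step 8 | 2-[3-(2-methoxy-6-{2-[4-(2-methoxyphenoxy)phenyl]ethyl}phenoxy)phenyl]acetic acid | COc1cccc(CCc2ccc(Oc3ccccc3OC)cc2)c1Oc1cccc(CC(=O)O)c1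
F2 | step 8 | 2-[3-(2-methoxy-6-{2-[4-(2-methoxyphenoxy)phenyl]ethyl}phenoxy)phenyl]acetyl chloride | COc1cccc(CCc2ccc(Oc3ccccc3OC)cc2)c1Oc1cccc(CC(=O)Cl)c1
F3 | step 8 | macrocyclic deoxybenzoin dimethyl ether (C=O on ring D C4, OMe on ring D C1 and on ring B) | COc1ccc2cc1Oc1ccc(cc1)CCc1cccc(OC)c1Oc1cccc(c1)CC2=O
F4 | step 8 | marchantin C dimethyl ether | COc1ccc2cc1Oc1ccc(cc1)CCc1cccc(OC)c1Oc1cccc(c1)CC2
F5 | step 7 | 4-(2-hydroxyphenoxy)benzaldehyde | O=Cc1ccc(Oc2ccccc2O)cc1
F6 | step 7 | 2-(4-ethenylphenoxy)phenol | C=Cc1ccc(Oc2ccccc2O)cc1
F7 | step 7 | 2-[3-(2-ethenyl-6-methoxyphenoxy)phenyl]acetic acid | COc1cccc(C=C)c1Oc1cccc(CC(=O)O)c1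
F8 | step 7 | 2-(4-ethenylphenoxy)phenyl 2-[3-(2-ethenyl-6-methoxyphenoxy)phenyl]acetate | COc1cccc(C=C)c1Oc1cccc(CC(=O)Oc2ccccc2Oc2ccc(C=C)cc2)c1
F9 | step 7 | macrocyclic stilbene lactone (18-membered, alkene between rings A and B, E/Z not fixed) | O=C1Cc2cccc(c2)Oc2c(OC)cccc2C=Cc2ccc(cc2)Oc2ccccc2O1
F10 | step 4 | methyl 3-hydroxyphenylacetate | COC(=O)Cc1cccc(O)c1
F11 | step 4 | methyl 2-[3-(2-formyl-6-methoxyphenoxy)phenyl]acetate | COc1cccc(C=O)c1Oc1cccc(CC(=O)OC)c1
F0 | step 9 | none | none
A1 | alternative 1 | open-chain dihalide (ring A iodide, ring B C1 bromide, both phenols as methyl ethers) | COc1ccc(CCc2cccc(Oc3c(OC)cccc3Br)c2)cc1Oc1ccc(I)cc1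
A2 | alternative 1 | macrocyclic diarylalkyne dimethyl ether | COc1ccc2cc1Oc1ccc(cc1)C#Cc1cccc(OC)c1Oc1cccc(c1)CC2
A3 | alternative 2 | open-chain ring A styrene with 2-aryloxy-3-(trifluoromethylsulfonyloxy)cyclohex-2-enone | COc1ccc(CCc2cccc(OC3=C(OS(=O)(=O)C(F)(F)F)CCCC3=O)c2)cc1Oc1ccc(C=C)cc1
A4 | alternative 2 | macrocyclic 3-alkyl-2-aryloxycyclohex-2-enone | COc1ccc2cc1Oc1ccc(cc1)CCC1=C(Oc3cccc(c3)CC2)C(=O)CCC1
A5 | alternative 3 | open-chain ring D 2-fluorobenzaldehyde with free ring A phenol (ring B methyl ether) | O=Cc1ccc(CCc2cccc(Oc3c(OC)cccc3CCc3ccc(O)cc3)c2)cc1F
A6 | alternative 3 | macrocyclic ring D aldehyde (ring B methyl ether) | O=Cc1ccc2cc1Oc1ccc(cc1)CCc1cccc(OC)c1Oc1cccc(c1)CC2
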